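**Retrosynthetic overview**

1. The two esters go on last. The C8 carbinol comes from reagent-controlled reduction of a ring-B enone.
2. Ring B (seven-membered) comes from a cyclohexanone by Ito–Saegusa one-carbon ring expansion, which inserts C7 between C8 (C=O) and C6 (C–Me).
3. Ring A (five-membered) comes from a cyclohexene by ozonolysis and intramolecular aldol condensation, which closes the C2–C3 bond. The enabling feature: C8a–C1–C2, C3–C3a and the isopropyl methine on C3 are six contiguous carbons, i.e. a cyclohex-4-ene fused at C3a–C8a in which the methine was bonded to C2. C3 therefore ends up carrying the exocyclic carbon and the unsaturation used for its hydroxyl.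
4. The resulting cis-decalin is the Diels–Alder adduct of 2,6-dimethyl-1,4-benzoquinone and butadiene. It already holds C3a, C8a (angular methyl), C4 and C8 (carbonyls), C5 and C6 (with its methyl).
5. Ring order: two six-membered rings (Diels–Alder), then ring A (contraction), then ring B (expansion).

Key step: step 5

Locants are those of the target as an octahydroazulene: ring A = C1, C2, C3, C3a, C8a; ring B = C3a, C4–C8, C8a. The same locants hold for ring A in the hydrindane intermediates.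

Assumption: the oxazaborolidinium catalyst of step 1 is used in the enantiomeric form that gives (4aS,8aR)-3; the (S)-prolinol-derived catalyst is written, and its mirror image is taken if the sense of induction is opposite.

**Route**

Step 1
Reactants: 1 2,6-dimethyl-1,4-benzoquinone; 2 buta-1,3-diene
Product: 3 (4aS,8aR)-2,8a-dimethyl-4a,5,8,8a-tetrahydronaphthalene-1,4-dione (cis-fused)
Conditions: 2 (excess), (S)-1-(2-methylphenyl)-3,3-diphenyltetrahydro-1H,3H-pyrrolo[1,2-c][1,3,2]oxazaborole protonated with HNTf2 (20 mol %), CH2Cl2, −78 to −40 °C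
Reagents that add atoms: buta-1,3-diene (2), C=CC=C
Why: Enantioselective quinone Diels–Alder reaction under chiral cationic oxazaborolidine catalysis; suprafacial addition to a methyl-substituted C=C sets the angular methyl (C8a) and the ring-fusion hydrogen (C3a) cis, and the catalyst, bound to the carbonyl that has α-vinyl hydrogens, selects the enantiotopic face.

Step 2
Reactants: 3 (4aS,8aR)-2,8a-dimethyl-4a,5,8,8a-tetrahydronaphthalene-1,4-dione
Product: 4 (4aS,8aR)-2,8a-dimethyl-2,3,4a,5,8,8a-hexahydronaphthalene-1,4-dione (epimers at the methyl-bearing CH)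
Conditions: Zn dust, AcOH, 0 °C to rt
Reagents that add atoms: none
Why: Dissolving-metal conjugate reduction of the ene-dione C=C leaves the isolated cyclohexene untouched; the new methyl-bearing centre forms as a mixture, which does not matter because it becomes sp2 again in step 11.

Step 3
Reactants: 4 (4aS,8aR)-2,8a-dimethyl-2,3,4a,5,8,8a-hexahydronaphthalene-1,4-dione
Product: 5 (4R,4aS,8aR)-4-hydroxy-2,8a-dimethyl-3,4,4a,5,8,8a-hexahydronaphthalen-1(2H)-one
Conditions: NaBH4 (0.3 equiv), MeOH/CH2Cl2, −78 °C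
Reagents that add atoms: none
Why: Chemoselective hydride reduction of the less hindered ketone (the other is flanked by a quaternary and a tertiary carbon); hydride should add from the convex face of the cis-decalin (the side of the angular methyl), which places the hydroxyl cis to the cyclohexene ring as required for C4.

Step 4
Reactants: 5 (4R,4aS,8aR)-4-hydroxy-2,8a-dimethyl-3,4,4a,5,8,8a-hexahydronaphthalen-1(2H)-one; 6 4-(acetyloxy)benzoyl chloride
Product: 7 (1R,4aR,8aS)-3,4a-dimethyl-4-oxo-1,2,3,4,4a,5,8,8a-octahydronaphthalen-1-yl 4-(acetyloxy)benzoate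
Conditions: pyridine, DMAP (cat.), CH2Cl2, 0 °C to rt
Reagents that add atoms: 4-(acetyloxy)benzoyl chloride (6), CC(=O)Oc1ccc(cc1)C(Cl)=O
Why: DMAP-catalysed acylation (nucleophilic acyl substitution) installs the aroyl group of the target with its phenol masked as the acetate and removes the free hydroxyl before the aldehyde chemistry; no stereocentre is touched.

Step 5
Reactants: 7 (1R,4aR,8aS)-3,4a-dimethyl-4-oxo-1,2,3,4,4a,5,8,8a-octahydronaphthalen-1-yl 4-(acetyloxy)benzoate
Product: 10 (3aS,4R,7aR)-3-formyl-6,7a-dimethyl-7-oxo-3a,4,5,6,7,7a-hexahydro-1H-inden-4-yl 4-(acetyloxy)benzoate, via secondary ozonide 8 (not isolated), via dialdehyde 9 (not isolated)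
Conditions: O3, CH2Cl2, −78 °C; PPh3, −78 °C to rt; then dibenzylammonium trifluoroacetate (20 mol %), toluene, 60 °C
Reagents that add atoms: ozone, O=[O+][O-]
Why: Ozone adds to the isolated cis-disubstituted C=C (1,3-dipolar cycloaddition, cycloreversion, recombination to the 1,2,4-trioxolane), PPh3 reduces the ozonide to the 1,6-dialdehyde, and the ammonium salt turns the aldehyde whose α-CH2 sits on C3a into its enamine, which adds to the other formyl group before water and amine are lost to give the conjugated enal. The closest known reaction type is the ozonolysis/intramolecular aldol condensation that contracts cyclohexenes to cyclopent-1-ene-1-carbaldehydes. Ring A is closed in the 5-(enolexo)-exo-trig mode by formation of the C2–C3 bond. No new stereocentre is created (C2 and C3 become sp2), and C3a and C8a, which are not enolisable at this oxidation level, are carried over unchanged. The step needs chemoselective ozonolysis (the benzoate ring is electron-poor and there is no other C=C) and regioselective aldolisation: the alternative donor CH2 is neopentylic to the quaternary C8a, so attack through it is retarded and the enal with the formyl group remote from the quaternary carbon should dominate. In one operation the cyclohexene becomes the ring-A cyclopentene carrying the future isopropyl carbon on C3 and the unsaturation used to place the C3 hydroxyl.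

Step 6
Reactants: 10 (3aS,4R,7aR)-3-formyl-6,7a-dimethyl-7-oxo-3a,4,5,6,7,7a-hexahydro-1H-inden-4-yl 4-(acetyloxy)benzoate
Product: 11 (3aS,4R,7aR)-3-(1-hydroxyethyl)-6,7a-dimethyl-7-oxo-3a,4,5,6,7,7a-hexahydro-1H-inden-4-yl 4-(acetyloxy)benzoate (carbinol epimers)
Conditions: MeTi(OiPr)3, THF, −78 to 0 °C
Reagents that add atoms: methyltitanium triisopropoxide, C[Ti](OC(C)C)(OC(C)C)OC(C)C
Why: Organotitanium 1,2-addition is selective for the aldehyde over the hindered ketone and the esters; the carbinol epimers converge in step 7.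

Step 7
Reactants: 11 (3aS,4R,7aR)-3-(1-hydroxyethyl)-6,7a-dimethyl-7-oxo-3a,4,5,6,7,7a-hexahydro-1H-inden-4-yl 4-(acetyloxy)benzoate
Product: 12 (3aR,4R,7aR)-3-acetyl-6,7a-dimethyl-7-oxo-3a,4,5,6,7,7a-hexahydro-1H-inden-4-yl 4-(acetyloxy)benzoate
Conditions: Dess–Martin periodinane, NaHCO3, CH2Cl2, rt
Reagents that add atoms: none
Why: Dess–Martin oxidation of the secondary allylic alcohol gives the conjugated methyl ketone; no stereocentre is formed.

Step 8
Reactants: 12 (3aR,4R,7aR)-3-acetyl-6,7a-dimethyl-7-oxo-3a,4,5,6,7,7a-hexahydro-1H-inden-4-yl 4-(acetyloxy)benzoate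
Product: 14 (3R,3aS,4R,7aR)-3-acetyl-3-hydroxy-6,7a-dimethyl-7-oxo-octahydro-1H-inden-4-yl 4-(acetyloxy)benzoate, via hydroperoxide 13 (not isolated)
Conditions: Mn(dpm)3 [tris(2,2,6,6-tetramethylheptane-3,5-dionato)manganese] (10 mol %), PhSiH3, O2 (1 atm), iPrOH/CH2Cl2, 0 °C; then P(OEt)3
Reagents that add atoms: dioxygen, O=O
Why: Mukaiyama-type hydrogen-atom-transfer α-hydroxylation of an enone (H-atom addition at C2, O2 capture of the tertiary α-keto radical at C3, reduction of the hydroperoxide); O2 should enter on the convex face (the side of H-3a and the angular methyl, anti to the ring-B bond at C3a), which sets the C3 hydroxyl cis to H-3a.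

Step 9
Reactants: 14 (3R,3aS,4R,7aR)-3-acetyl-3-hydroxy-6,7a-dimethyl-7-oxo-octahydro-1H-inden-4-yl 4-(acetyloxy)benzoate
Product: 15 (3R,3aS,4R,7aR)-3-hydroxy-6,7a-dimethyl-7-oxo-3-(prop-1-en-2-yl)octahydro-1H-inden-4-yl 4-(acetyloxy)benzoate
Conditions: Zn, CH2Br2, TiCl4, THF/CH2Cl2, 0 °C to rt
Reagents that add atoms: dibromomethane, BrCBr
Why: Takai–Lombardo methylenation is a non-basic olefination that converts the methyl ketone into the isopropenyl group without α-ketol rearrangement and leaves the far more hindered ring ketone and the esters alone.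

Step 10
Reactants: 15 (3R,3aS,4R,7aR)-3-hydroxy-6,7a-dimethyl-7-oxo-3-(prop-1-en-2-yl)octahydro-1H-inden-4-yl 4-(acetyloxy)benzoate
Product: 16 (3S,3aS,4R,7aR)-3-hydroxy-6,7a-dimethyl-7-oxo-3-(propan-2-yl)octahydro-1H-inden-4-yl 4-(acetyloxy)benzoate
Conditions: H2 (1 atm), PtO2, EtOAc, rt
Reagents that add atoms: none
Why: Catalytic hydrogenation of the only C=C bond present (1,1-disubstituted) gives the isopropyl group; no stereocentre is formed.

Step 11
Reactants: 16 (3S,3aS,4R,7aR)-3-hydroxy-6,7a-dimethyl-7-oxo-3-(propan-2-yl)octahydro-1H-inden-4-yl 4-(acetyloxy)benzoate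
Product: 17 (3S,3aS,4R,7aR)-6,7a-dimethyl-3-(propan-2-yl)-3,7-bis(trimethylsilyloxy)-2,3,3a,4,5,7a-hexahydro-1H-inden-4-yl 4-(acetyloxy)benzoate
Conditions: TMSOTf (3 equiv), Et3N, CH2Cl2, 0 °C to rt
Reagents that add atoms: trimethylsilyl triflate, C[Si](C)(C)OS(=O)(=O)C(F)(F)F
Why: Soft enolisation and silylation; the ketone has a single enolisable α-carbon, so the tetrasubstituted silyl enol ether forms regiospecifically, the epimers at the methyl-bearing carbon converge, and the tertiary alcohol is silylated as well.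

Step 12
Reactants: 17 (3S,3aS,4R,7aR)-6,7a-dimethyl-3-(propan-2-yl)-3,7-bis(trimethylsilyloxy)-2,3,3a,4,5,7a-hexahydro-1H-inden-4-yl 4-(acetyloxy)benzoate
Product: 18 siloxycyclopropane of 17 (CH2 bridging the two former enol ether carbons; cyclopropane centres undefined)
Conditions: Et2Zn, CH2I2, toluene, 0 °C to rt
Reagents that add atoms: diiodomethane, ICI
Why: Furukawa-modified Simmons–Smith cyclopropanation of the electron-rich silyl enol ether (the only C=C bond) adds the carbon that becomes C7; the cyclopropane stereocentres are destroyed in step 13.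

Step 13
Reactants: 18 siloxycyclopropane of 17
Product: 20 (3S,3aS,4R,8aR)-3-hydroxy-6,8a-dimethyl-8-oxo-3-(propan-2-yl)-1,2,3,3a,4,5,8,8a-octahydroazulen-4-yl 4-(acetyloxy)benzoate, via β-chloro ketone 19 (not isolated)
Conditions: FeCl3 (2.2 equiv), DMF, 0 °C to rt; 1 M HCl work-up; then Et3N, CH2Cl2, rt
Reagents that add atoms: none
Why: Ito–Saegusa ring expansion: one-electron oxidation of the siloxycyclopropane by FeCl3 cleaves the internal cyclopropane bond to the tertiary C6 radical, chlorine transfer gives the β-chloro cycloheptanone, and E1cB loss of HCl gives the C6=C7–C8=O enone, while the acidic work-up frees the tertiary alcohol.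

Step 14
Reactants: 20 (3S,3aS,4R,8aR)-3-hydroxy-6,8a-dimethyl-8-oxo-3-(propan-2-yl)-1,2,3,3a,4,5,8,8a-octahydroazulen-4-yl 4-(acetyloxy)benzoate
Product: 21 (3S,3aS,4R,8S,8aR)-3,8-dihydroxy-6,8a-dimethyl-3-(propan-2-yl)-1,2,3,3a,4,5,8,8a-octahydroazulen-4-yl 4-(acetyloxy)benzoate
Conditions: (R)-1-methyl-3,3-diphenyltetrahydro-1H,3H-pyrrolo[1,2-c][1,3,2]oxazaborole [(R)-Me-CBS] (20 mol %), catecholborane, toluene, −78 °C
Reagents that add atoms: none
Why: Corey–Bakshi–Shibata 1,2-reduction of the enone; with the quaternary C8a as the large flank and the vinylic C7 as the small one, the (R)-catalyst should deliver hydride to the face that gives the (8S)-alcohol, which is also the convex face of the cis-fused bicycle, so reagent and substrate control should agree.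

Step 15
Reactants: 21 (3S,3aS,4R,8S,8aR)-3,8-dihydroxy-6,8a-dimethyl-3-(propan-2-yl)-1,2,3,3a,4,5,8,8a-octahydroazulen-4-yl 4-(acetyloxy)benzoate; 22 3-methylbutanoyl chloride
Product: 23 (3S,3aS,4R,8S,8aR)-3-hydroxy-6,8a-dimethyl-8-[(3-methylbutanoyl)oxy]-3-(propan-2-yl)-1,2,3,3a,4,5,8,8a-octahydroazulen-4-yl 4-(acetyloxy)benzoate
Conditions: pyridine, DMAP, CH2Cl2, 0 °C to rt
Reagents that add atoms: 3-methylbutanoyl chloride (22), CC(C)CC(Cl)=O
Why: DMAP-catalysed acylation of the secondary allylic alcohol; the tertiary C3 alcohol is too hindered to react.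

Step 16
Reactants: 23 (3S,3aS,4R,8S,8aR)-3-hydroxy-6,8a-dimethyl-8-[(3-methylbutanoyl)oxy]-3-(propan-2-yl)-1,2,3,3a,4,5,8,8a-octahydroazulen-4-yl 4-(acetyloxy)benzoate
Product: 24 (3S,3aS,4R,8S,8aR)-3-hydroxy-6,8a-dimethyl-8-[(3-methylbutanoyl)oxy]-3-(propan-2-yl)-1,2,3,3a,4,5,8,8a-octahydroazulen-4-yl 4-hydroxybenzoate
Conditions: pyrrolidine (2 equiv), CH2Cl2, 0 °C
Reagents that add atoms: none
Why: Chemoselective aminolysis of the phenolic acetate (an aryl ester is a far better acyl donor than the two alkyl esters) liberates the phenol and should give the target.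

**Compound list**

1 | 2,6-dimethyl-1,4-benzoquinone | CC1=CC(=O)C=C(C)C1=O | starting material
2 | buta-1,3-diene | C=CC=C | starting material
3 | (4aS,8aR)-2,8a-dimethyl-4a,5,8,8a-tetrahydronaphthalene-1,4-dione | CC1=CC(=O)[C@H]2CC=CC[C@@]2(C)C1=O | intermediate
4 | (4aS,8aR)-2,8a-dimethyl-2,3,4a,5,8,8a-hexahydronaphthalene-1,4-dione (epimers at C2) | CC1C(=O)[C@]2(C)CC=CC[C@@H]2C(=O)C1 | intermediate
5 | (4R,4aS,8aR)-4-hydroxy-2,8a-dimethyl-3,4,4a,5,8,8a-hexahydronaphthalen-1(2H)-one (epimers at C2) | CC1C(=O)[C@]2(C)CC=CC[C@@H]2[C@H](O)C1 | intermediate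
6 | 4-(acetyloxy)benzoyl chloride | CC(=O)Oc1ccc(cc1)C(Cl)=O | starting material
7 | (1R,4aR,8aS)-3,4a-dimethyl-4-oxo-1,2,3,4,4a,5,8,8a-octahydronaphthalen-1-yl 4-(acetyloxy)benzoate (epimers at C3) | CC1C(=O)[C@]2(C)CC=CC[C@@H]2[C@H](OC(=O)c2ccc(OC(C)=O)cc2)C1 | intermediate
8 | secondary ozonide (1,2,4-trioxolane) of 7 | CC1C(=O)[C@]2(C)CC3OOC(O3)C[C@@H]2[C@H](OC(=O)c2ccc(OC(C)=O)cc2)C1 | intermediate
9 | (1R,2S,3R)-3,5-dimethyl-4-oxo-2,3-bis(2-oxoethyl)cyclohexyl 4-(acetyloxy)benzoate | CC1C(=O)[C@](C)(CC=O)[C@H](CC=O)[C@H](OC(=O)c2ccc(OC(C)=O)cc2)C1 | intermediate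
10 | (3aS,4R,7aR)-3-formyl-6,7a-dimethyl-7-oxo-3a,4,5,6,7,7a-hexahydro-1H-inden-4-yl 4-(acetyloxy)benzoate (cis-fused; epimers at C6) | CC1C(=O)[C@]2(C)CC=C(C=O)[C@@H]2[C@H](OC(=O)c2ccc(OC(C)=O)cc2)C1 | intermediate
11 | (3aS,4R,7aR)-3-(1-hydroxyethyl)-6,7a-dimethyl-7-oxo-3a,4,5,6,7,7a-hexahydro-1H-inden-4-yl 4-(acetyloxy)benzoate (carbinol epimers) | CC1C(=O)[C@]2(C)CC=C(C(C)O)[C@@H]2[C@H](OC(=O)c2ccc(OC(C)=O)cc2)C1 | intermediate
12 | (3aR,4R,7aR)-3-acetyl-6,7a-dimethyl-7-oxo-3a,4,5,6,7,7a-hexahydro-1H-inden-4-yl 4-(acetyloxy)benzoate | CC1C(=O)[C@]2(C)CC=C(C(C)=O)[C@@H]2[C@H](OC(=O)c2ccc(OC(C)=O)cc2)C1 | intermediate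
13 | (3R,3aS,4R,7aR)-3-acetyl-3-hydroperoxy-6,7a-dimethyl-7-oxo-octahydro-1H-inden-4-yl 4-(acetyloxy)benzoate | CC1C(=O)[C@]2(C)CC[C@](OO)(C(C)=O)[C@@H]2[C@H](OC(=O)c2ccc(OC(C)=O)cc2)C1 | intermediate
14 | (3R,3aS,4R,7aR)-3-acetyl-3-hydroxy-6,7a-dimethyl-7-oxo-octahydro-1H-inden-4-yl 4-(acetyloxy)benzoate (OH cis to H-3a and the angular methyl) | CC1C(=O)[C@]2(C)CC[C@](O)(C(C)=O)[C@@H]2[C@H](OC(=O)c2ccc(OC(C)=O)cc2)C1 | intermediate
15 | (3R,3aS,4R,7aR)-3-hydroxy-6,7a-dimethyl-7-oxo-3-(prop-1-en-2-yl)octahydro-1H-inden-4-yl 4-(acetyloxy)benzoate | CC1C(=O)[C@]2(C)CC[C@](O)(C(C)=C)[C@@H]2[C@H](OC(=O)c2ccc(OC(C)=O)cc2)C1 | intermediate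
16 | (3S,3aS,4R,7aR)-3-hydroxy-6,7a-dimethyl-7-oxo-3-(propan-2-yl)octahydro-1H-inden-4-yl 4-(acetyloxy)benzoate | CC1C(=O)[C@]2(C)CC[C@](O)(C(C)C)[C@@H]2[C@H](OC(=O)c2ccc(OC(C)=O)cc2)C1 | intermediate
17 | (3S,3aS,4R,7aR)-6,7a-dimethyl-3-(propan-2-yl)-3,7-bis(trimethylsilyloxy)-2,3,3a,4,5,7a-hexahydro-1H-inden-4-yl 4-(acetyloxy)benzoate | CC1=C(O[Si](C)(C)C)[C@]2(C)CC[C@](O[Si](C)(C)C)(C(C)C)[C@@H]2[C@H](OC(=O)c2ccc(OC(C)=O)cc2)C1 | intermediate
18 | siloxycyclopropane of 17 (tricyclic; CH2 across the former enol ether C=C) | CC12CC1(O[Si](C)(C)C)[C@]3(C)CC[C@](O[Si](C)(C)C)(C(C)C)[C@@H]3[C@H](OC(=O)c1ccc(OC(C)=O)cc1)C2 | intermediate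
19 | (3S,3aS,4R,8aR)-6-chloro-3-hydroxy-6,8a-dimethyl-8-oxo-3-(propan-2-yl)decahydroazulen-4-yl 4-(acetyloxy)benzoate | CC1(Cl)CC(=O)[C@]2(C)CC[C@](O)(C(C)C)[C@@H]2[C@H](OC(=O)c2ccc(OC(C)=O)cc2)C1 | intermediate
20 | (3S,3aS,4R,8aR)-3-hydroxy-6,8a-dimethyl-8-oxo-3-(propan-2-yl)-1,2,3,3a,4,5,8,8a-octahydroazulen-4-yl 4-(acetyloxy)benzoate | CC1=CC(=O)[C@]2(C)CC[C@](O)(C(C)C)[C@@H]2[C@H](OC(=O)c2ccc(OC(C)=O)cc2)C1 | intermediate
21 | (3S,3aS,4R,8S,8aR)-3,8-dihydroxy-6,8a-dimethyl-3-(propan-2-yl)-1,2,3,3a,4,5,8,8a-octahydroazulen-4-yl 4-(acetyloxy)benzoate | CC1=C[C@H](O)[C@]2(C)CC[C@](O)(C(C)C)[C@@H]2[C@H](OC(=O)c2ccc(OC(C)=O)cc2)C1 | intermediate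
22 | 3-methylbutanoyl chloride | CC(C)CC(Cl)=O | starting material
23 | (3S,3aS,4R,8S,8aR)-3-hydroxy-6,8a-dimethyl-8-[(3-methylbutanoyl)oxy]-3-(propan-2-yl)-1,2,3,3a,4,5,8,8a-octahydroazulen-4-yl 4-(acetyloxy)benzoate | CC1=C[C@H](OC(=O)CC(C)C)[C@]2(C)CC[C@](O)(C(C)C)[C@@H]2[C@H](OC(=O)c2ccc(OC(C)=O)cc2)C1 | intermediate
24 | (3S,3aS,4R,8S,8aR)-3-hydroxy-6,8a-dimethyl-8-[(3-methylbutanoyl)oxy]-3-(propan-2-yl)-1,2,3,3a,4,5,8,8a-octahydroazulen-4-yl 4-hydroxybenzoate | CC1=C[C@H](OC(=O)CC(C)C)[C@]2(C)CC[C@](O)(C(C)C)[C@@H]2[C@H](OC(=O)c2ccc(O)cc2)C1 | target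

**Step count and risks**

Total step count: 16. Longest linear sequence: 16 steps (1 and 2 to 24).

Three steps most likely to fail:

Step 12 (the ring expansion, with steps 11 and 13). The zinc carbenoid may not add to the tetrasubstituted silyl enol ether next to the quaternary carbon, or the cyclopropane may open without ring enlargement. The fallback sets out from 16: Lewis-acid-catalysed diazoalkane homologation (Sc(OTf)3 cat., TMSCHN2, toluene, rt; aqueous HCl work-up), in which the less substituted α-carbon C6 migrates, should give the saturated ring-expanded ketone (3S,3aS,4R,8aR)-3-hydroxy-6,8a-dimethyl-8-oxo-3-(propan-2-yl)decahydroazulen-4-yl 4-(acetyloxy)benzoate F1. Its only possible silyl enol ether (TMSOTf, Et3N), the bis-silyl compound F2, is dehydrogenated by Saegusa–Ito oxidation with Pd(OAc)2 (divalent palladium) in MeCN, and acidic work-up comes back to the route at 20.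

Step 8. Oxygen may trap the planar α-keto radical with poor facial selectivity, or the radical may be reduced without oxygenation. The fallback sets out from 12: rhodium-catalysed 1,4-hydrosilylation (RhCl(PPh3)3, Et3SiH, benzene, 50 °C) should give the triethylsilyl enol ether F3, and Rubottom oxidation with dimethyldioxirane (acetone, −40 °C, a bulkier electrophile approaching the same convex face) and acidic work-up comes back to the route at 14.

Step 14. Catalyst control and the substrate's own bias may be mismatched next to the quaternary carbon, giving poor facial selectivity at C8. The fallback sets out from 20: reduction under substrate control (NaBH4, CeCl3, MeOH, −78 °C) to the 8-epimeric alcohol (3S,3aS,4R,8R,8aR)-3,8-dihydroxy-6,8a-dimethyl-3-(propan-2-yl)-1,2,3,3a,4,5,8,8a-octahydroazulen-4-yl 4-(acetyloxy)benzoate F4, then Mitsunobu esterification with 3-methylbutanoic acid (PPh3, DIAD, toluene, 0 °C to rt), which inverts C8 and comes back to the route at 23.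

Further compounds
F1 | step 12 | (3S,3aS,4R,8aR)-3-hydroxy-6,8a-dimethyl-8-oxo-3-(propan-2-yl)decahydroazulen-4-yl 4-(acetyloxy)benzoate (epimers at C6) | CC1CC(=O)[C@]2(C)CC[C@](O)(C(C)C)[C@@H]2[C@H](OC(=O)c2ccc(OC(C)=O)cc2)C1
F2 | step 12 | (3S,3aS,4R,8aR)-6,8a-dimethyl-3-(propan-2-yl)-3,8-bis(trimethylsilyloxy)-1,2,3,3a,4,5,6,8a-octahydroazulen-4-yl 4-(acetyloxy)benzoate | CC1C=C(O[Si](C)(C)C)[C@]2(C)CC[C@](O[Si](C)(C)C)(C(C)C)[C@@H]2[C@H](OC(=O)c2ccc(OC(C)=O)cc2)C1
F3 | step 8 | (3aS,4R,7aR)-6,7a-dimethyl-7-oxo-3-[1-(triethylsilyloxy)ethylidene]octahydro-1H-inden-4-yl 4-(acetyloxy)benzoate | CC1C(=O)[C@]2(C)CCC(=C(C)O[Si](CC)(CC)CC)[C@@H]2[C@H](OC(=O)c2ccc(OC(C)=O)cc2)C1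
F4 | step 14 | (3S,3aS,4R,8R,8aR)-3,8-dihydroxy-6,8a-dimethyl-3-(propan-2-yl)-1,2,3,3a,4,5,8,8a-octahydroazulen-4-yl 4-(acetyloxy)benzoate | CC1=C[C@@H](O)[C@]2(C)CC[C@](O)(C(C)C)[C@@H]2[C@H](OC(=O)c2ccc(OC(C)=O)cc2)C1
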